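**Retrosynthetic overview**
- The three C18–O bonds of the carboxyl group, and with them the C4 stereocentre, are made last by site-selective enzymatic oxidation of the equatorial 4α-methyl of copalyl acetate.
- Copalyl acetate comes from (13E)-labd-13-ene-8α,15-diol: the exocyclic 8(17)-alkene by dehydration of the equatorial 8α-alcohol, the ester by selective acetylation of the primary allylic hydroxyl.
- The C15–O bond and the 13E alkene of that diol come from a 1,3-acetoxy shift of the tertiary allylic acetate of sclareol diacetate.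
- Rings A and B (with C5, C9, C10) are not formed in the route; they are taken intact from (−)-sclareol, and no C–C bond is made.

Assumption: the SMILES is read as (13E)-15-acetoxylabda-8(17),13-dien-18-oic acid of the normal labdane series (4R,5R,9S,10R; carboxyl α, trans to the C10 methyl), and bulk fragrance-grade (−)-sclareol is taken as the cheap commercial starting material.

**Step 1**
Reactants: 1 (−)-sclareol [(13R)-labd-14-ene-8α,13-diol]
Product: 2 sclareol diacetate [(13R)-labd-14-ene-8α,13-diyl diacetate]
Conditions: AcCl (4 equiv), N,N-dimethylaniline (5 equiv), CH2Cl2, 0 °C to rt, 24 h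
Reagents that add atoms: acetyl chloride, CC(=O)Cl
Why: O-acylation (esterification) of both hindered tertiary alcohols with an acid chloride buffered by a weak aniline base avoids ionisation of the allylic carbinol (no manoyl oxide, no dienes) and touches no stereocentre.

**Step 2**
Reactants: 2 sclareol diacetate
Product: 4 (13E)-labd-13-ene-8α,15-diol, via rearranged diacetate 3 (not isolated)
Conditions: PdCl2(MeCN)2 (5 mol%), THF, rt, 3 h; then NaOMe (0.5 equiv), MeOH, reflux, 16 h; recrystallisation
Reagents that add atoms: none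
Why: Overman-type divalent-palladium-catalysed [3,3] (cyclisation-induced) allylic acetate rearrangement passes through a six-membered acetoxonium intermediate, makes the C15–O bond and the trisubstituted alkene (13E favoured, about 3:1, the 8-acetate is inert), and Zemplén methanolysis then frees both hydroxyls so that the 13Z isomer is removed by crystallisation of the diol.

**Step 3**
Reactants: 4 (13E)-labd-13-ene-8α,15-diol
Product: 6 copalyl acetate [(13E)-labda-8(17),13-dien-15-yl acetate], via hydroxy acetate 5 (not isolated)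
Conditions: AcCl (1.05 equiv), pyridine (6 equiv), CH2Cl2, −20 °C, 1 h; then SOCl2 (1.5 equiv), −78 to −40 °C, 1 h; AgNO3-impregnated silica
Reagents that add atoms: acetyl chloride, CC(=O)Cl
Why: Pyridine-buffered acylation is selective for the primary allylic hydroxyl, and the equatorial 8α-chlorosulfite then undergoes anti-periplanar E2 elimination for which only the C17 methyl hydrogens are aligned (the C7 and C9 ring hydrogens are gauche to the leaving group), giving the exocyclic 8(17)-alkene (Hofmann-type regiochemistry) without forming a stereocentre.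

**Step 4**
Reactants: 6 copalyl acetate
Product: 9 (13E)-15-acetoxylabda-8(17),13-dien-18-oic acid (target), via 18-alcohol 7 (not isolated), via 18-aldehyde 8 (not isolated)
Conditions: CYP720B4 variant (Picea sitchensis heme-thiolate diterpene C18 oxidase, ring C pocket enlarged by directed evolution) with cytochrome P450 reductase, E. coli membrane fraction, NADP+ (cat.), phosphite dehydrogenase, Na2HPO3 (6 equiv), air (O2), K2HPO4/KH2PO4 buffer pH 7.5, 2-hydroxypropyl-β-cyclodextrin, 28 °C, 24 h
Reagents that add atoms: dioxygen, O=O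
Why: Proposed new method: a conifer diterpene C18 oxidase is re-targeted from tricyclic abietane and pimarane olefins to the bicyclic labdane ester 6; its ferryl-oxo porphyrin radical cation (tetravalent iron) abstracts a hydrogen atom from the equatorial 4α-methyl held over the heme and returns hydroxyl by oxygen rebound (first C18–O bond, 7), two further turnovers through the gem-diol give aldehyde 8 and acid 9, and the enzyme's choice between the two diastereotopic C4 methyls creates the C4 stereocentre (R, carboxyl α, trans to the C10 methyl), ring A of 6 being identical to that of the native substrates and the alkenes lying as far from iron as the diene units of those substrates; the closest known reactions are the native three-step C18 oxidation of abietadiene and isopimaradiene to resin acids by this enzyme family and the microbial C18 hydroxylation of sclareol.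

**Compound list**
1 | (−)-sclareol, (13R)-labd-14-ene-8α,13-diol (5S,8R,9R,10S) | C[C@@]1(O)CC[C@@H]2[C@](C)(CCCC2(C)C)[C@H]1CC[C@@](C)(O)C=C | starting material
2 | sclareol diacetate, (13R)-labd-14-ene-8α,13-diyl diacetate | C[C@@]1(OC(C)=O)CC[C@@H]2[C@](C)(CCCC2(C)C)[C@H]1CC[C@@](C)(OC(C)=O)C=C | intermediate
3 | (13E)-labd-13-ene-8α,15-diyl diacetate | C[C@@]1(OC(C)=O)CC[C@@H]2[C@](C)(CCCC2(C)C)[C@H]1CC/C(C)=C/COC(C)=O | intermediate (not isolated)
4 | (13E)-labd-13-ene-8α,15-diol | C[C@@]1(O)CC[C@@H]2[C@](C)(CCCC2(C)C)[C@H]1CC/C(C)=C/CO | intermediate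
5 | (13E)-8α-hydroxylabd-13-en-15-yl acetate | C[C@@]1(O)CC[C@@H]2[C@](C)(CCCC2(C)C)[C@H]1CC/C(C)=C/COC(C)=O | intermediate (not isolated)
6 | copalyl acetate of the normal series, (13E)-labda-8(17),13-dien-15-yl acetate (5S,9S,10S) | C=C1CC[C@@H]2[C@](C)(CCCC2(C)C)[C@H]1CC/C(C)=C/COC(C)=O | intermediate
7 | (13E)-18-hydroxylabda-8(17),13-dien-15-yl acetate (CH2OH α at C4) | C=C1CC[C@@H]2[C@](C)(CCC[C@@]2(C)CO)[C@H]1CC/C(C)=C/COC(C)=O | intermediate (not isolated)
8 | (13E)-15-acetoxylabda-8(17),13-dien-18-al (CHO α at C4) | C=C1CC[C@@H]2[C@](C)(CCC[C@@]2(C)C=O)[C@H]1CC/C(C)=C/COC(C)=O | intermediate (not isolated)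
9 | (13E)-15-acetoxylabda-8(17),13-dien-18-oic acid (4R,5R,9S,10R) | C=C1CC[C@@H]2[C@](C)(CCC[C@@]2(C)C(=O)O)[C@H]1CC/C(C)=C/COC(C)=O | target

**Step count and risks**
Total step count: 4 (six transformations, two one-flask pairs). Longest linear sequence: 4.

Most likely to fail:

- **Step 4** (new enzymatic oxidation: low activity on a labdane, stalling at 7 or 8, esterase loss of the acetate). The fallback uses known chemistry, sets out from 1 and comes back to the route at 9.
  - Whole cells of Mucor plumbeus (or a Cunninghamella strain) hydroxylate sclareol at C18 beside C3, and chromatography gives (13R)-labd-14-ene-8α,13,18-triol F6.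
  - Dess–Martin periodinane oxidises only the primary neopentyl alcohol, giving 8α,13-dihydroxylabd-14-en-18-al F7.
  - NaClO2/NaH2PO4/2-methyl-2-butene then gives 8α,13-dihydroxylabd-14-en-18-oic acid F8.
  - The chemistry of steps 1 to 3 is repeated with the carboxyl left free. AcCl/N,N-dimethylaniline gives 8α,13-diacetoxylabd-14-en-18-oic acid F9 (the mixed anhydride is hydrolysed on aqueous work-up).
  - PdCl2(MeCN)2 gives (13E)-8α,15-diacetoxylabd-13-en-18-oic acid F10.
  - Excess NaOMe in MeOH gives (13E)-8α,15-dihydroxylabd-13-en-18-oic acid F11.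
  - AcCl/pyridine gives (13E)-15-acetoxy-8α-hydroxylabd-13-en-18-oic acid F12.
  - SOCl2/pyridine, followed by aqueous NaHCO3 to hydrolyse the hindered acyl chloride, gives 9.

- **Step 2** (the acetoxy shift gives only about 3:1 13E:13Z, with loss on crystallisation). The fallback is stereospecific, sets out from 1 and comes back at 4.
  - KMnO4 (MgSO4, aqueous acetone, 0 °C) degrades the vinyl carbinol to 8α-hydroxy-14,15-dinorlabdan-13-one F1.
  - Excess LiN(iPr)2 and then ClP(O)(OEt)2 give the terminal enol phosphate, diethyl 8α-hydroxy-14,15-dinorlabd-13(16)-en-13-yl phosphate F2.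
  - More LiN(iPr)2 in the same flask eliminates it to the terminal alkyne 15,16-dinorlabd-13-yn-8α-ol F3.
  - Negishi zirconium-catalysed methylalumination (Me3Al, Cp2ZrCl2, CH2Cl2) adds methyl and aluminium syn, giving the (E)-alkenyldimethylalane F4.
  - n-BuLi and then (CH2O)n hydroxymethylate F4 to 4 as a single geometric isomer.

- **Step 3** (ionisation of the chlorosulfite would give the endocyclic 7-ene and 8-ene). The fallback sets out from 5, isolated after the acetylation, and comes back at 6. It replaces the external-base anti elimination with an intramolecular syn elimination.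
  - Methyl N-(triethylammoniosulfonyl)carbamate (Burgess reagent) in benzene at 50 °C converts the tertiary alcohol into the triethylammonium 8-O-[N-(methoxycarbonyl)sulfamate] of 5 F5.
  - F5 collapses through a coplanar cyclic transition state that only a C17 hydrogen can reach, giving 6.

**Further compounds**
F1 | step 2 | 8α-hydroxy-14,15-dinorlabdan-13-one | C[C@@]1(O)CC[C@@H]2[C@](C)(CCCC2(C)C)[C@H]1CCC(C)=O
F2 | step 2 | diethyl 8α-hydroxy-14,15-dinorlabd-13(16)-en-13-yl phosphate | C[C@@]1(O)CC[C@@H]2[C@](C)(CCCC2(C)C)[C@H]1CCC(=C)OP(=O)(OCC)OCC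
F3 | step 2 | 15,16-dinorlabd-13-yn-8α-ol | C[C@@]1(O)CC[C@@H]2[C@](C)(CCCC2(C)C)[C@H]1CCC#C
F4 | step 2 | (13E)-15-nor-8α-hydroxylabd-13-en-14-yl(dimethyl)alane | C[C@@]1(O)CC[C@@H]2[C@](C)(CCCC2(C)C)[C@H]1CC/C(C)=C/[Al](C)C
F5 | step 3 | triethylammonium 8-O-[N-(methoxycarbonyl)sulfamate] of (13E)-8α-hydroxylabd-13-en-15-yl acetate | C[C@@]1(OS(=O)(=O)[N-]C(=O)OC)CC[C@@H]2[C@](C)(CCCC2(C)C)[C@H]1CC/C(C)=C/COC(C)=O.CC[NH+](CC)CC
F6 | step 4 | 18-hydroxysclareol, (13R)-labd-14-ene-8α,13,18-triol | C[C@@]1(O)CC[C@@H]2[C@](C)(CCC[C@@]2(C)CO)[C@H]1CC[C@@](C)(O)C=C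
F7 | step 4 | 8α,13-dihydroxylabd-14-en-18-al | C[C@@]1(O)CC[C@@H]2[C@](C)(CCC[C@@]2(C)C=O)[C@H]1CC[C@@](C)(O)C=C
F8 | step 4 | 8α,13-dihydroxylabd-14-en-18-oic acid | C[C@@]1(O)CC[C@@H]2[C@](C)(CCC[C@@]2(C)C(=O)O)[C@H]1CC[C@@](C)(O)C=C
F9 | step 4 | 8α,13-diacetoxylabd-14-en-18-oic acid | C[C@@]1(OC(C)=O)CC[C@@H]2[C@](C)(CCC[C@@]2(C)C(=O)O)[C@H]1CC[C@@](C)(OC(C)=O)C=C
F10 | step 4 | (13E)-8α,15-diacetoxylabd-13-en-18-oic acid | C[C@@]1(OC(C)=O)CC[C@@H]2[C@](C)(CCC[C@@]2(C)C(=O)O)[C@H]1CC/C(C)=C/COC(C)=O
F11 | step 4 | (13E)-8α,15-dihydroxylabd-13-en-18-oic acid | C[C@@]1(O)CC[C@@H]2[C@](C)(CCC[C@@]2(C)C(=O)O)[C@H]1CC/C(C)=C/CO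
F12 | step 4 | (13E)-15-acetoxy-8α-hydroxylabd-13-en-18-oic acid | C[C@@]1(O)CC[C@@H]2[C@](C)(CCC[C@@]2(C)C(=O)O)[C@H]1CC/C(C)=C/COC(C)=O
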